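Percent of the Q charged is the unit of the readings, and in that unit the alder and maple runs rise and fall nearly alike.

| setting | alder | maple | flask |
|---|---|---|---|
| Q | 0.0034 M | 0.0075 M | 0.0050 M |
| Z | 1 µM | 1 µM | 1.0 µM |
| remark | run made earlier | run made earlier |  |
| time |  |  | 50 min |

- alder (time / min: E / %): 0.667: 33.5; 1.50: 35.8; 4.00: 35.0; 10.0: 32.2; 25.0: 27.4; 60.0: 17.7
- maple (time / min: E / %): 0.667: 31.4; 1.50: 35.5; 4.00: 34.7; 10.0: 32.8; 25.0: 27.5; 60.0: 19.2

(each reading ± 0.3 percentage points)

- what may be going on: L -> D; Q -> J; Z <-> G; Q + Z <-> L; L <-> Z + E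

- when, up to 50 min, the flask holds most E
- the amount of E, in percent of the Q charged, at that time

The reckoning here follows the rate of E, not the concentrations. Between 10.0 min and 60.0 min, alder loses E at 0.0120 min⁻¹ and maple at 0.0107 min⁻¹. Their mean, 0.0113 min⁻¹, is the fade rate λ, the apparent first-order constant of the fall of E, taken as the fraction lost per minute.

Carrying the mean reading at 4.00 min back to the start gives a plateau P of 36.5%, which has faded to 36.2% at 0.667 min. The gaps to that value in the two runs give a rise rate r of 3.46 min⁻¹, their mean, which is taken for the flask, whose charge of Q is more than alder's and less than maple's.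

The rise starts far faster than the fade, and its speed shrinks exponentially at r. It meets the fade once it has slowed by the factor r/λ, 306, which takes ln(r/λ)/r, or 1.65 min. Putting that time back into the tail gives a peak of 35.7%.

The forecast gives 1.8 min and 35.7%, holding that “The maximum falls where the rise meets the drain”. Its time is later than the one reckoned here.

The flask gives 1.68 min and 35.8%.

    L → D (k = 0.00320 s⁻¹)
    Q → J (k = 3.30 × 10⁻⁴ s⁻¹)
    Z ⇌ G (K = 0.270, k = 0.00170 s⁻¹)
    Q + Z ⇌ L (K = 170 L mol⁻¹, k = 1.60 × 10⁵ L mol⁻¹ s⁻¹)
    L ⇌ Z + E (K = 0.00340 M, k = 260 s⁻¹)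

From that peak, λ gives 20.7% of E in the flask at 50 min, where the flask holds 20.2%. The neighbouring flask is the same flask read later, at 80 min. The same fade over that longer time gives 14.8%, and the neighbouring flask holds 14.6% of E.

The earlier runs and the new flask are calculated from invented constants, noise included.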